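**Plan**

Locants follow the target: C1 quaternary (bears C15H2OAc), C2–C5 rest of ring A (C3 OAc, C4 OH, C5 CMe2), C6 cage apex, C7 bridge CH2, C8–C10 cyclopropane (C10 methyl), C11 CHOAc; α is the face of ring A that carries C15.
Retrosynthetic cuts: C3–O/C4–O (cis-hydroxylation of a C3=C4 alkene), C6–C7 (enolate alkylation), C8–C9, C8–C10 and the C15–O–C7 ester (carbene [2+1]), C9=C10 (metathesis), C1–C15 and C1–C9 (homologation of a C1 ketone), C6–C11 (aldol), one C5–CH3 (cuprate).
Forward order: ring A comes from 2-methylcyclohexenone; ring C1/C6/C11/C10/C9 closes by metathesis; cyclopropane and δ-lactone form in the key step; the C6–C7 bond then closes the cage; the ring A diol monoacetate comes last.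
Enabling feature: C1 is quaternary and holds C15 on the face of ring C1/C6/C11/C10/C9 on which the C7–C8 bridge must lie, so a carbene hung from the C15 oxygen reaches C9=C10 only on that face and finds no C1–H to insert into.
Stereochemistry: C4 by CBS reduction; C4 steers C6 (aldol), C6 steers C1 (hydroxymethylation); the C15 tether fixes C8, C9, C10; the cage fixes C6; equilibrating reduction sets C11; diaxial opening in the Woodward reaction sets C3 and C4.

Key step: step 13

Remark: 9 is an E/Z mixture and 10 a mixture of C1 epimers, each converging in the following step; 7 is drawn as the anti aldol, whose C11 epimer would converge at step 17.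

**Route**

Step 1
Reactants: 1 2-methylcyclohex-2-en-1-one
Product: 2 (S)-2-methylcyclohex-2-en-1-ol
Conditions: (R)-2-methyl-CBS-oxazaborolidine (0.1 equiv), BH3·SMe2, THF, −20 °C
Reagents that add atoms: none
Why: Corey–Bakshi–Shibata reduction, in which the borane-bound oxazaborolidine binds the ketone with the α-methylated alkenyl arm as the large group and delivers hydride to one enantioface, setting C4 as S.

Step 2
Reactants: 2 (S)-2-methylcyclohex-2-en-1-ol
Product: 3 (S)-tert-butyldimethyl[(2-methylcyclohex-2-en-1-yl)oxy]silane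
Conditions: TBSCl, imidazole, DMF, 20 °C
Reagents that add atoms: tert-butyldimethylsilyl chloride, CC(C)(C)[Si](C)(C)Cl
Why: Imidazole-promoted silylation of the secondary allylic alcohol gives a silyl ether that should survive every step up to step 21, with no change at C4.

Step 3
Reactants: 3 (S)-tert-butyldimethyl[(2-methylcyclohex-2-en-1-yl)oxy]silane
Product: 4 (S)-4-[(tert-butyldimethylsilyl)oxy]-3-methylcyclohex-2-en-1-one
Conditions: dirhodium tetracaprolactamate Rh2(cap)4 (1 mol %), tBuOOH, K2CO3, CH2Cl2, 20 °C
Reagents that add atoms: tert-butyl hydroperoxide, CC(C)(C)OO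
Why: Dirhodium-catalysed allylic C–H oxidation with tert-butyl hydroperoxide turns the ring allylic methylene (future C1) into the enone carbonyl, while the C4–H geminal to the bulky silyloxy group is shielded and C4 is untouched.

Step 4
Reactants: 4 (S)-4-[(tert-butyldimethylsilyl)oxy]-3-methylcyclohex-2-en-1-one, 5 methacrolein
Product: 7 (2S,4S)-4-[(tert-butyldimethylsilyl)oxy]-2-[(1R)-1-hydroxy-2-methylprop-2-en-1-yl]-3,3-dimethylcyclohexan-1-one, via lithium enolate 6 (not isolated)
Conditions: Me2CuLi, Et2O, −20 °C; then ZnCl2, −78 °C; then 5, −78 °C; aq. NH4Cl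
Reagents that add atoms: lithium dimethylcuprate, [Li+].C[Cu-]C
Why: Tandem cuprate conjugate addition–aldol reaction, in which methyl adds to the β-carbon C5 (no stereocentre) and the regiodefined C1/C6 zinc enolate attacks methacrolein through a chair Zimmerman–Traxler transition state, entering C6 axially on the face opposite the pseudoaxial C5 methyl and the C4 silyloxy group (side chain trans to OTBS) and giving the anti C6/C11 pair expected for a ring (E)-enolate.

Step 5
Reactants: 7 (2S,4S)-4-[(tert-butyldimethylsilyl)oxy]-2-[(1R)-1-hydroxy-2-methylprop-2-en-1-yl]-3,3-dimethylcyclohexan-1-one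
Product: 8 (2S,4S)-4-[(tert-butyldimethylsilyl)oxy]-3,3-dimethyl-2-{(1R)-2-methyl-1-[(triethylsilyl)oxy]prop-2-en-1-yl}cyclohexan-1-one
Conditions: Et3SiOTf, 2,6-lutidine, CH2Cl2, −78 °C
Reagents that add atoms: triethylsilyl trifluoromethanesulfonate, CC[Si](CC)(CC)OS(=O)(=O)C(F)(F)F
Why: Low-temperature silylation with the silyl triflate and a hindered base caps the aldol hydroxyl before retro-aldol cleavage can set in, leaving C6 and C11 unchanged.

Step 6
Reactants: 8 (2S,4S)-4-[(tert-butyldimethylsilyl)oxy]-3,3-dimethyl-2-{(1R)-2-methyl-1-[(triethylsilyl)oxy]prop-2-en-1-yl}cyclohexan-1-one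
Product: 9 methyl enol ether of 8 (C1=CH–OMe in place of C1=O, E/Z mixture)
Conditions: MeOCH2PPh3Cl, KN(SiMe3)2, THF, 0 to 20 °C
Reagents that add atoms: (methoxymethyl)triphenylphosphonium chloride, COC[P+](c1ccccc1)(c1ccccc1)c1ccccc1.[Cl-]
Why: Wittig olefination with the methoxymethylene ylide homologates the C1 ketone by one carbon, and because the only unhindered enolisation is towards C2, C6 should not epimerise and the C11 silyloxy group should not be eliminated.

Step 7
Reactants: 9 methyl enol ether of 8
Product: 10 aldehyde with C1–H and the C9 formyl group on ring A (C1 epimers, trans isomer drawn)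
Conditions: Hg(OAc)2, THF/H2O, 0 °C; then aq. KI
Reagents that add atoms: water, O
Why: Oxymercuration of the electron-rich enol ether followed by iodide-induced demercuration is a neutral enol ether hydrolysis that frees the C9 aldehyde without cleaving the acid-labile triethylsilyl ether, and the C1 mixture it gives is erased in step 8.

Step 8
Reactants: 10 aldehyde with C1–H and the C9 formyl group
Product: 11 hydroxymethyl aldehyde with quaternary C1 (C9 formyl β, C15 hydroxymethyl α)
Conditions: aq. CH2O (37 %), K2CO3, THF/H2O, 40 °C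
Reagents that add atoms: formaldehyde, C=O
Why: Crossed aldol reaction with formaldehyde (hydroxymethylation of an α-branched aldehyde), in which the C1 enolate is attacked on the face opposite the bulky C6 side chain, so that C15 ends trans to C11 and the formyl carbon C9 cis to it, which fixes the quaternary centre C1.

Step 9
Reactants: 11 hydroxymethyl aldehyde with quaternary C1
Product: 12 diene carbinol (C1 carries the C9 vinyl group β and the C15 hydroxymethyl group α)
Conditions: MePPh3Br, KN(SiMe3)2 (excess ylide), THF, −78 to 0 °C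
Reagents that add atoms: methyltriphenylphosphonium bromide, C[P+](c1ccccc1)(c1ccccc1)c1ccccc1.[Br-]
Why: Wittig methylenation of the neopentyl aldehyde with excess ylide at low temperature, where olefination should outrun retro-aldol loss of formaldehyde from the alkoxide, gives the C9 vinyl group without touching C1.

Step 10
Reactants: 12 diene carbinol
Product: 13 cis-hydrindenol (C15 alcohol, C9=C10, C11 OTES β, C4 OTBS α)
Conditions: second-generation Grubbs catalyst RuCl2(=CHPh)(PCy3)(H2IMes) (5 mol %), CH2Cl2, 40 °C
Reagents that add atoms: none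
Why: Ring-closing metathesis of the 1,6-diene, possible because the vinyl group on C1 and the C11 side chain on C6 are cis, expels ethene and forms the trisubstituted C9=C10 bond of the five-membered ring.

Step 11
Reactants: 13 cis-hydrindenol, 14 bromoacetyl bromide
Product: 15 C15 bromoacetate of 13
Conditions: pyridine, CH2Cl2, 0 °C
Reagents that add atoms: none
Why: O-Acylation of the primary neopentyl alcohol with the acid bromide and pyridine installs the two-carbon tether on the C15 oxygen.

Step 12
Reactants: 15 C15 bromoacetate of 13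
Product: 16 C15 diazoacetate of 13
Conditions: TsNHNHTs, DBU, THF, 0 °C
Reagents that add atoms: N,N'-ditosylhydrazine, Cc1ccc(cc1)S(=O)(=O)NNS(=O)(=O)c1ccc(C)cc1
Why: Diazo synthesis by substitution–elimination, in which the bromoacetate alkylates N,N'-ditosylhydrazine and DBU then expels two sulfinate ions, under conditions that leave both silyl ethers intact.

Step 13
Reactants: 16 C15 diazoacetate of 13
Product: 17 cyclopropane-fused δ-lactone (C7 lactone carbonyl on C8, ring oxygen on C15)
Conditions: Rh2(OAc)4 (1 mol %), CH2Cl2, 40 °C, slow addition of 16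
Reagents that add atoms: none
Why: Rh2(OAc)4 extrudes N2 from the diazoacetate and the electrophilic rhodium carbene adds to the electron-rich trisubstituted C9=C10 bond in a concerted, asynchronous [2+1] step, the well-known intramolecular metal-carbene cyclopropanation of a homoallylic diazoacetate. The cyclopropane (C8, C9, C10) closes by this [2+1] addition and the six-membered lactone (C7, O, C15, C1, C9, C8) closes in the same event, the O–C15–C1 tether allowing only the fused mode with the carbonyl carbon C7 endo on C8. C8, C9 and C10 are set by the tether: C15 sits on the α face of C1, so the carbene can reach only the α face of the alkene. The step needs chemoselectivity for alkene addition over C–H insertion and carbene dimerisation: C1 is quaternary, so the usual γ-lactone-forming insertion has no hydrogen, insertion at C2 or C6 would be a slower six-ring process, and slow addition keeps the diazo concentration low. The C11 silyl ether lies on the β face and the C4 silyl ether is remote, so neither should intercept the carbene.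

Step 14
Reactants: 17 cyclopropane-fused δ-lactone
Product: 18 C7,C15-diol (C11 OTES, C4 OTBS)
Conditions: LiAlH4, THF, 0 °C
Reagents that add atoms: none
Why: Hydride reduction of the δ-lactone with LiAlH4 gives the C7/C15 diol while both silyl ethers and the cyclopropane stay intact.

Step 15
Reactants: 18 C7,C15-diol
Product: 19 C7 iodide with free C15 alcohol
Conditions: I2, PPh3, imidazole, CH2Cl2, 0 °C
Reagents that add atoms: iodine, II
Why: Appel-type iodination, in which both hydroxyls can form alkoxyphosphonium ions but iodide displaces only at the cyclopropylcarbinyl carbon C7, SN2 attack at the neopentyl carbon C15 being blocked and that oxyphosphonium returning the alcohol on work-up.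

Step 16
Reactants: 19 C7 iodide with free C15 alcohol
Product: 20 iodo diol (C11 OH, C15 OH, C4 OTBS)
Conditions: HF·pyridine, pyridine, THF, 0 °C
Reagents that add atoms: none
Why: Buffered HF·pyridine removes the triethylsilyl ether selectively (desilylation), the hindered tert-butyldimethylsilyl ether at C4 being far slower to cleave.

Step 17
Reactants: 20 iodo diol
Product: 21 C11 ketone C15 aldehyde with the C7 iodide
Conditions: Dess–Martin periodinane, NaHCO3, CH2Cl2, 20 °C
Reagents that add atoms: none
Why: Dess–Martin oxidation converts the C11 carbinol into the cyclopropyl ketone and the C15 alcohol into a non-enolisable aldehyde under buffered, non-basic conditions that spare the primary iodide.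

Step 18
Reactants: 21 C11 ketone C15 aldehyde with the C7 iodide
Product: 22 cage keto aldehyde (C6–C7 bond closed, C11 ketone, C15 aldehyde)
Conditions: KOtBu, THF, −78 to 0 °C
Reagents that add atoms: none
Why: Intramolecular enolate alkylation (SN2), in which C6 carries the only enolisable hydrogen and its enolate attacks the endo iodomethyl carbon C7 held directly above the α face of the five-membered ring, closing the cage and fixing C6, while O-alkylation would give a far more strained bridged enol ether.

Step 19
Reactants: 22 cage keto aldehyde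
Product: 23 cage diol (C11 OH on the C7 side, C15 OH, C4 OTBS)
Conditions: Al(OiPr)3, iPrOH, toluene, reflux, acetone not distilled off
Reagents that add atoms: none
Why: Meerwein–Ponndorf–Verley reduction under reversible conditions reduces the aldehyde and should give the thermodynamically preferred C11 alcohol, whose hydroxyl sits on the C7 side of the bridge, away from the ring A methylene C2 that crowds the other position, whereas an irreversible hydride would attack from the C7 side and give the wrong epimer.

Step 20
Reactants: 23 cage diol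
Product: 24 C11,C15-diacetate (C4 OTBS)
Conditions: Ac2O, DMAP, Et3N, CH2Cl2, 20 °C
Reagents that add atoms: acetic anhydride, CC(=O)OC(C)=O
Why: DMAP-catalysed acetylation esterifies the primary C15 and the hindered secondary C11 hydroxyls with no change in configuration.

Step 21
Reactants: 24 C11,C15-diacetate (C4 OTBS)
Product: 25 C11,C15-diacetate with free C4 alcohol
Conditions: aq. HF (48 %), MeCN, 20 °C
Reagents that add atoms: none
Why: Fluoride-mediated desilylation with aqueous HF cleaves the hindered C4 silyl ether under conditions to which the acetates and the cyclopropane are stable.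

Step 22
Reactants: 25 C11,C15-diacetate with free C4 alcohol
Product: 26 C3=C4 alkene diacetate
Conditions: Burgess reagent, toluene, 70 °C
Reagents that add atoms: none
Why: Burgess dehydration (syn elimination through the sulfamate ester) can only remove a hydrogen from C3 because C5 is quaternary, so the C3=C4 alkene should form regiospecifically.

Step 23
Reactants: 26 C3=C4 alkene diacetate
Product: 28 CNP0197219.1, via trans-diaxial iodo acetate 27 (not isolated)
Conditions: I2, AgOAc, AcOH, 20 °C; then H2O, AcOH, 90 °C
Reagents that add atoms: silver acetate, CC(=O)[O-].[Ag+]; water, O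
Why: Woodward cis-hydroxylation, in which acetate opens the β-iodonium ion at C3 in the only trans-diaxial mode open to it (C4 is neopentyl, Fürst–Plattner rule), the axial C3 acetate then displaces the C4 iodide with silver assistance to give the α-face acetoxonium ion, and water opens its ortho acid to the axial C3 acetate and equatorial C4 hydroxyl, setting C3 and C4 on the more hindered α face.

**Compound list**

1 | 2-methylcyclohex-2-en-1-one | CC1=CCCCC1=O | starting material
2 | (S)-2-methylcyclohex-2-en-1-ol | CC1=CCCC[C@@H]1O | intermediate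
3 | (S)-tert-butyldimethyl[(2-methylcyclohex-2-en-1-yl)oxy]silane | CC1=CCCC[C@@H]1O[Si](C)(C)C(C)(C)C | intermediate
4 | (S)-4-[(tert-butyldimethylsilyl)oxy]-3-methylcyclohex-2-en-1-one | CC1=CC(=O)CC[C@@H]1O[Si](C)(C)C(C)(C)C | intermediate
5 | methacrolein (2-methylprop-2-enal) | CC(=C)C=O | starting material
6 | lithium enolate (C1–OLi, C1=C6) of (S)-4-[(tert-butyldimethylsilyl)oxy]-3,3-dimethylcyclohexanone | [Li]OC1=CC(C)(C)[C@@H](O[Si](C)(C)C(C)(C)C)CC1 | intermediate
7 | (2S,4S)-4-[(tert-butyldimethylsilyl)oxy]-2-[(1R)-1-hydroxy-2-methylprop-2-en-1-yl]-3,3-dimethylcyclohexan-1-one | C=C(C)[C@H](O)[C@H]1C(=O)CC[C@H](O[Si](C)(C)C(C)(C)C)C1(C)C | intermediate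
8 | (2S,4S)-4-[(tert-butyldimethylsilyl)oxy]-3,3-dimethyl-2-{(1R)-2-methyl-1-[(triethylsilyl)oxy]prop-2-en-1-yl}cyclohexan-1-one | C=C(C)[C@H](O[Si](CC)(CC)CC)[C@H]1C(=O)CC[C@H](O[Si](C)(C)C(C)(C)C)C1(C)C | intermediate
9 | methyl enol ether of 8 (C1=CH–OMe, E/Z mixture) | C=C(C)[C@H](O[Si](CC)(CC)CC)[C@H]1C(=COC)CC[C@H](O[Si](C)(C)C(C)(C)C)C1(C)C | intermediate
10 | ring A carbaldehyde (C1–H, C9 formyl; C6 side chain and silyl ethers as in 8; trans C1 epimer drawn) | C=C(C)[C@H](O[Si](CC)(CC)CC)[C@H]1[C@H](C=O)CC[C@H](O[Si](C)(C)C(C)(C)C)C1(C)C | intermediate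
11 | hydroxymethyl aldehyde (quaternary C1: C9 formyl cis, C15 hydroxymethyl trans to the C6 side chain) | C=C(C)[C@H](O[Si](CC)(CC)CC)[C@H]1[C@](C=O)(CO)CC[C@H](O[Si](C)(C)C(C)(C)C)C1(C)C | intermediate
12 | diene carbinol (C1: C9 vinyl cis, C15 hydroxymethyl trans to the C6 side chain) | C=C(C)[C@H](O[Si](CC)(CC)CC)[C@H]1[C@](C=C)(CO)CC[C@H](O[Si](C)(C)C(C)(C)C)C1(C)C | intermediate
13 | cis-hydrindenol (C15 alcohol, C9=C10, C11 OTES β, C4 OTBS α) | OC[C@]12CC[C@H](O[Si](C)(C)C(C)(C)C)C(C)(C)[C@H]1[C@@H](O[Si](CC)(CC)CC)C(C)=C2 | intermediate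
14 | bromoacetyl bromide | BrCC(Br)=O | starting material
15 | C15 bromoacetate of 13 | BrCC(=O)OC[C@]12CC[C@H](O[Si](C)(C)C(C)(C)C)C(C)(C)[C@H]1[C@@H](O[Si](CC)(CC)CC)C(C)=C2 | intermediate
16 | C15 diazoacetate of 13 (key-step precursor) | [N-]=[N+]=CC(=O)OC[C@]12CC[C@H](O[Si](C)(C)C(C)(C)C)C(C)(C)[C@H]1[C@@H](O[Si](CC)(CC)CC)C(C)=C2 | intermediate
17 | cyclopropane-fused δ-lactone (C7 carbonyl endo on C8; key-step product) | O=C1OC[C@]23CC[C@H](O[Si](C)(C)C(C)(C)C)C(C)(C)[C@H]2[C@@H](O[Si](CC)(CC)CC)[C@]4(C)[C@H]1[C@H]34 | intermediate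
18 | C7,C15-diol (C11 OTES, C4 OTBS) | OC[C@]12CC[C@H](O[Si](C)(C)C(C)(C)C)C(C)(C)[C@H]1[C@@H](O[Si](CC)(CC)CC)[C@]3(C)[C@H](CO)[C@H]23 | intermediate
19 | C7 iodide, C15 alcohol (C11 OTES, C4 OTBS) | OC[C@]12CC[C@H](O[Si](C)(C)C(C)(C)C)C(C)(C)[C@H]1[C@@H](O[Si](CC)(CC)CC)[C@]3(C)[C@H](CI)[C@H]23 | intermediate
20 | iodo diol (C7 iodide, C11 OH, C15 OH, C4 OTBS) | OC[C@]12CC[C@H](O[Si](C)(C)C(C)(C)C)C(C)(C)[C@H]1[C@@H](O)[C@]3(C)[C@H](CI)[C@H]23 | intermediate
21 | C11 ketone, C15 aldehyde, C7 iodide (C4 OTBS) | O=C[C@]12CC[C@H](O[Si](C)(C)C(C)(C)C)C(C)(C)[C@H]1C(=O)[C@]3(C)[C@H](CI)[C@H]23 | intermediate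
22 | cage keto aldehyde (C6–C7 closed, C11 ketone, C15 aldehyde, C4 OTBS) | O=C[C@]12CC[C@H](O[Si](C)(C)C(C)(C)C)C(C)(C)[C@]13C[C@@H]1[C@H]2[C@]1(C)C3=O | intermediate
23 | cage diol (C11 OH on the C7 side, C15 OH, C4 OTBS) | OC[C@]12CC[C@H](O[Si](C)(C)C(C)(C)C)C(C)(C)[C@]13C[C@@H]1[C@H]2[C@]1(C)[C@H]3O | intermediate
24 | C11,C15-diacetate (C4 OTBS) | CC(=O)OC[C@]12CC[C@H](O[Si](C)(C)C(C)(C)C)C(C)(C)[C@]13C[C@@H]1[C@H]2[C@]1(C)[C@H]3OC(C)=O | intermediate
25 | C11,C15-diacetate, C4 alcohol | CC(=O)OC[C@]12CC[C@H](O)C(C)(C)[C@]13C[C@@H]1[C@H]2[C@]1(C)[C@H]3OC(C)=O | intermediate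
26 | C3=C4 alkene diacetate | CC(=O)OC[C@]12CC=CC(C)(C)[C@]13C[C@@H]1[C@H]2[C@]1(C)[C@H]3OC(C)=O | intermediate
27 | trans-diaxial iodo acetate (C3 OAc α, C4 I β) | CC(=O)OC[C@]12C[C@H](OC(C)=O)[C@@H](I)C(C)(C)[C@]13C[C@@H]1[C@H]2[C@]1(C)[C@H]3OC(C)=O | intermediate
28 | CNP0197219.1 | CC(=O)OC[C@]12C[C@H](OC(C)=O)[C@H](O)C(C)(C)[C@]13C[C@@H]1[C@H]2[C@]1(C)[C@H]3OC(C)=O | target

**Count and risks**

Total step count: 23. Longest linear sequence: 23 steps (fully linear from 1).

Step 23 is the most exposed. Acetate may fail to enter the hindered axial position at C3, the syn-axial C15 acetate may take part in the opening, silver-assisted departure of the neopentyl iodide may set off a methyl shift from C5, and acyl migration may scramble the monoacetate. The fallback leaves from 26 and returns at 28. Epoxidation with mCPBA on the less hindered β face should give the 3β,4β-epoxide F1. Acetolysis (AcOH, NaOAc, 60 °C) should open it trans-diaxially at C3 to the 3α-acetoxy-4β-alcohol F2. Dess–Martin oxidation should give the 3α-acetoxy 4-ketone F3. NaBH4 with CeCl3 in methanol at −78 °C should then add hydride from the β face, because the α approach is flanked by the axial C3 acetoxy group and the axial C5 methyl, and give 28 with the acetate already on C3.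

Step 18 comes next. Removal of the shielded C6 hydrogen may be slow, the alkoxide may add to or degrade the aldehyde, and the strained closure may lose out to intermolecular reaction. The fallback leaves from 21 and returns at 22. Soft enolisation with Me3SiOTf and Et3N should give the trimethylsilyl enol ether F4. AgOTf in CH2Cl2 at −78 °C should then pull off iodide so that the enol ether carbon C6 captures the developing cyclopropylcarbinyl cation at C7. This is a Lewis-acid-promoted α-alkylation of a silyl enol ether by an ionisable halide and needs no strong base.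

Step 15 is third. The pre-organised 1,5-diol may cyclodehydrate to a tetrahydropyran, or the two primary hydroxyls may not be told apart cleanly. The fallback leaves from 17 and returns at 20. AlMe3 with Me2NH·HCl should open the lactone to the hydroxy N,N-dimethylamide F5. Et3SiOTf with 2,6-lutidine should give the bis(triethylsilyl) ether amide F6. LiBHEt3 should reduce the tertiary amide to the C7 primary alcohol F7. I2, PPh3 and imidazole should then iodinate the only free hydroxyl to give the C7 iodide F8. HF·pyridine should remove both triethylsilyl groups and return 20.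

Further compounds
F1 | step 23 | 3β,4β-epoxide of 26 | CC(=O)OC[C@]12C[C@H]4O[C@H]4C(C)(C)[C@]13C[C@@H]1[C@H]2[C@]1(C)[C@H]3OC(C)=O
F2 | step 23 | 3α-acetoxy-4β-alcohol (C11,C15-diacetate) | CC(=O)OC[C@]12C[C@H](OC(C)=O)[C@@H](O)C(C)(C)[C@]13C[C@@H]1[C@H]2[C@]1(C)[C@H]3OC(C)=O
F3 | step 23 | 3α-acetoxy 4-ketone (C11,C15-diacetate) | CC(=O)OC[C@]12C[C@H](OC(C)=O)C(=O)C(C)(C)[C@]13C[C@@H]1[C@H]2[C@]1(C)[C@H]3OC(C)=O
F4 | step 18 | trimethylsilyl enol ether of 21 (C6=C11–OSiMe3) | O=C[C@]12CC[C@H](O[Si](C)(C)C(C)(C)C)C(C)(C)C1=C(O[Si](C)(C)C)[C@]3(C)[C@H](CI)[C@H]23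
F5 | step 15 | hydroxy N,N-dimethylamide (C7 amide on C8, C15 OH) | OC[C@]12CC[C@H](O[Si](C)(C)C(C)(C)C)C(C)(C)[C@H]1[C@@H](O[Si](CC)(CC)CC)[C@]3(C)[C@H](C(=O)N(C)C)[C@H]23
F6 | step 15 | bis(triethylsilyl) ether amide (C11 and C15 OTES) | CC[Si](CC)(CC)OC[C@]12CC[C@H](O[Si](C)(C)C(C)(C)C)C(C)(C)[C@H]1[C@@H](O[Si](CC)(CC)CC)[C@]3(C)[C@H](C(=O)N(C)C)[C@H]23
F7 | step 15 | C7 primary alcohol (C11 and C15 OTES) | CC[Si](CC)(CC)OC[C@]12CC[C@H](O[Si](C)(C)C(C)(C)C)C(C)(C)[C@H]1[C@@H](O[Si](CC)(CC)CC)[C@]3(C)[C@H](CO)[C@H]23
F8 | step 15 | C7 iodide (C11 and C15 OTES) | CC[Si](CC)(CC)OC[C@]12CC[C@H](O[Si](C)(C)C(C)(C)C)C(C)(C)[C@H]1[C@@H](O[Si](CC)(CC)CC)[C@]3(C)[C@H](CI)[C@H]23
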